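A direct plan would start from quercetin A1, which would be peracetylated to the pentaacetate A2, then selectively cleaved and methylated at O7 to give rhamnetin tetraacetate A3. Exchange of the acetates for three benzyl ethers would give tri-O-benzylrhamnetin A4, oxidation of C8–H of A4 with a diacyl peroxide under basic conditions would give the 8-acetate A5, and hydrogenolysis would finish. Its weakest steps would be:
(a) the C8–H acetoxylation, a C–O bond formation without close precedent in which attack at C6, O-acylation of the phenolate and radical decay of the peroxide compete, and which would be run on the most advanced material;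
(b) the acetate-to-benzyl protecting-group relay, three operations whose only gain is one methyl group;
(c) the benzylation that must stop at three of four hydroxyls, secured only by the lower reactivity of the chelated 5-OH.

**Plan of the new route.** Ring A is cut at C4a–C5 and C8–C8a, so that C5–C6–C7–C8 leave as one four-carbon piece, and ring B is cut off at C2–C1'. The enabling feature is that C5(OH)–C6(H)–C7(OMe)–C8(O) has exactly the pattern C(=O)–CH=C(OMe)–C(=O) of methyl semisquarate, while C4a=C8a is the C5=C6 bond of a 3-oxygenated 4-pyranone. Ring B and ring C (pyromeconic acid) are bought and joined by cross-coupling; ring A arises last, by ring expansion of a pyranonyl cyclobutenone. The C8 oxygen is acetylated at the moment it is created as an alkoxide, O5 emerges as the free chelated phenol and O7 arrives methylated. Hence no C–H oxidation of a flavonol, no choice among hydroxyls and no protecting-group relay on the core occurs.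

Key step: step 6

Remark: the target has no stereocentre; the stereocentres that appear on the way (carbinol carbon of 2, carbinol carbon of 10 and 11, C4a of 13) are racemic and are erased in steps 1 and 6.

**Step 1**
Reactants: 1 dimethyl squarate (3,4-dimethoxycyclobut-3-ene-1,2-dione)
Product: 3 3-methoxycyclobut-3-ene-1,2-dione (methyl semisquarate), via 4-hydroxy-2,3-dimethoxycyclobut-2-enone 2 (not isolated)
Conditions: LiAlH(O-t-Bu)3 (1.05 equiv), THF, −78 → −20 °C; H2O quench, extract; crude in CH2Cl2, conc. aq. HCl (cat.), 23 °C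
Reagents that add atoms: water O (re-adds after the hydroxyl has left as water; no net uptake)
Why: Hydride 1,2-addition to one carbonyl of the squarate ester followed by acid-catalysed allylic transposition with loss of methanol, the standard passage from a dialkyl squarate to an alkyl semisquarate; the carbinol stereocentre of 2 is lost in the transposition.

**Step 2**
Reactants: 4 pyromeconic acid (3-hydroxy-4H-pyran-4-one)
Product: 5 2-bromo-3-hydroxy-4H-pyran-4-one
Conditions: N-bromosuccinimide (1.0 equiv), MeCN, 0 → 23 °C, dark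
Reagents that add atoms: N-bromosuccinimide O=C1CCC(=O)N1Br
Why: Electrophilic bromination of the enolic 3-hydroxy-4-pyranone at C2, the enol β-carbon next to the hydroxyl, which is the site at which pyromeconic and kojic acid take up electrophiles (halogenation, aldol, Mannich reaction).

**Step 3**
Reactants: 5 2-bromo-3-hydroxy-4H-pyran-4-one
Product: 6 2-bromo-3-[(4-methoxybenzyl)oxy]-4H-pyran-4-one
Conditions: 4-methoxybenzyl chloride (1.2 equiv), K2CO3 (1.5 equiv), DMF, 50 °C
Reagents that add atoms: 4-methoxybenzyl chloride COc1ccc(CCl)cc1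
Why: Williamson O-alkylation of the acidic enolic hydroxyl; the 4-methoxybenzyl ether withstands hindered amide bases and heat and falls in the final hydrogenolysis together with the benzyl ethers.

**Step 4**
Reactants: 6 2-bromo-3-[(4-methoxybenzyl)oxy]-4H-pyran-4-one; 7 3,4-bis(benzyloxy)phenylboronic acid
Product: 8 2-[3,4-bis(benzyloxy)phenyl]-3-[(4-methoxybenzyl)oxy]-4H-pyran-4-one
Conditions: Pd(PPh3)4 (5 mol%), K2CO3 (2.5 equiv), DME–H2O (4:1), 80 °C, Ar
Reagents that add atoms: none
Why: Suzuki–Miyaura coupling, in which the C2–Br bond (a vinylogous acyl bromide) adds readily to zerovalent palladium and the electron-rich arylboronic acid transmetalates quickly, so that the C2–C1' bond forms while C5–H and C6–H stay untouched.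

**Step 5**
Reactants: 8 2-[3,4-bis(benzyloxy)phenyl]-3-[(4-methoxybenzyl)oxy]-4H-pyran-4-one; 3 3-methoxycyclobut-3-ene-1,2-dione
Product: 11 1-{6-[3,4-bis(benzyloxy)phenyl]-5-[(4-methoxybenzyl)oxy]-4-oxo-4H-pyran-2-yl}-2-methoxy-4-oxocyclobut-2-en-1-yl acetate (racemic), via 6-lithiopyranone 9 (not isolated), via lithium cyclobutenolate 10 (not isolated)
Conditions: lithium 2,2,6,6-tetramethylpiperidide (LiTMP, 1.1 equiv, from the amine and n-BuLi), THF, −78 °C, 15 min; cannulate into 3 (1.3 equiv), THF, −78 °C; then Ac2O (2.0 equiv), −78 → 0 °C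
Reagents that add atoms: acetic anhydride CC(=O)OC(C)=O; lithium 2,2,6,6-tetramethylpiperidide CC1(C)CCCC(C)(C)N1[Li] (its lithium is carried only by intermediates 9 and 10)
Why: Deprotonative lithiation of the γ-pyrone at the C–H next to the ring oxygen (the kinetic site, as in the C2 metalation of 3-substituted chromones and of 4-pyridones, the hindered amide not adding to the ring), 1,2-addition of the vinyllithium to the ketone-like carbonyl of 3 (the one flanked by C–OMe, the other being a deactivated vinylogous ester) as in organolithium additions to squarate esters, and O-acetylation of the tertiary alkoxide in the same flask; the carbinol stereocentre forms racemic and is destroyed in step 6.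

**Step 6**
Reactants: 11 1-{6-[3,4-bis(benzyloxy)phenyl]-5-[(4-methoxybenzyl)oxy]-4-oxo-4H-pyran-2-yl}-2-methoxy-4-oxocyclobut-2-en-1-yl acetate
Product: 14 8-acetoxy-2-[3,4-bis(benzyloxy)phenyl]-5-hydroxy-7-methoxy-3-[(4-methoxybenzyl)oxy]-4H-chromen-4-one, via dienylketene 12 (not isolated), via 4aH-chromene-4,5-dione tautomer 13 (not isolated)
Conditions: degassed p-xylene (0.02 M), 130 °C, Ar
Reagents that add atoms: none
Why: Heating should open the cyclobutenone by conrotatory four-electron cleavage of the C(=O)–C(OAc) bond to the (Z)-dienylketene 12, whose ketene carbon then closes onto the nucleophilic α-carbon (C5) of the pyranone in a disrotatory six-electron electrocyclization to give 13, and enolization of 13 delivers the aromatic ring A with its 5-OH locked in a hydrogen bond to the C4 carbonyl. The closest known reaction type is the Moore ring expansion of 4-aryl-, 4-heteroaryl- and 4-alkenyl-4-oxycyclobutenones to hydroquinone derivatives. Ring A is thus closed by electrocyclization at C4a–C5, the C8–C8a bond having been made in step 5, and ring C is carried in intact. The only new stereocentre, C4a of 13, is transient and is erased on tautomerization. The step needs outward rotation of the acetoxy group, which the known torquoselectivity of oxygen donors on the breaking carbon secures and which places the pyranone cis to the ketene; the site of closure is unambiguous because the other neighbour of the attachment carbon is the ring oxygen. The three oxygens of ring A are differentiated by origin (ketene carbonyl → free 5-OH, vinylogous ester → 7-OMe, capped carbinol → 8-OAc), and the acetate cannot migrate because it is flanked by the methyl ether and the ring oxygen.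

**Step 7**
Reactants: 14 8-acetoxy-2-[3,4-bis(benzyloxy)phenyl]-5-hydroxy-7-methoxy-3-[(4-methoxybenzyl)oxy]-4H-chromen-4-one
Product: 15 gossypetin 7-methyl ether 8-acetate
Conditions: H2 (1 atm), Pd/C (10 wt% Pd), EtOAc–THF (1:1), 23 °C
Reagents that add atoms: none
Why: Catalytic hydrogenolysis of the two benzyl ethers and the 4-methoxybenzyl ether in a neutral aprotic medium, which should leave the aryl acetate, the 7-methyl ether and the push-pull C2=C3 bond untouched.

**Compound list**
1 | dimethyl squarate (3,4-dimethoxycyclobut-3-ene-1,2-dione) | COC1=C(OC)C(=O)C1=O | starting material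
2 | 4-hydroxy-2,3-dimethoxycyclobut-2-en-1-one (racemic) | COC1=C(OC)C(O)C1=O | intermediate
3 | 3-methoxycyclobut-3-ene-1,2-dione (methyl semisquarate) | COC1=CC(=O)C1=O | intermediate
4 | pyromeconic acid (3-hydroxy-4H-pyran-4-one) | O=c1ccocc1O | starting material
5 | 2-bromo-3-hydroxy-4H-pyran-4-one | O=c1ccoc(Br)c1O | intermediate
6 | 2-bromo-3-[(4-methoxybenzyl)oxy]-4H-pyran-4-one | COc1ccc(COc2c(Br)occc2=O)cc1 | intermediate
7 | 3,4-bis(benzyloxy)phenylboronic acid | OB(O)c1ccc(OCc2ccccc2)c(OCc2ccccc2)c1 | starting material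
8 | 2-[3,4-bis(benzyloxy)phenyl]-3-[(4-methoxybenzyl)oxy]-4H-pyran-4-one | COc1ccc(COc2c(-c3ccc(OCc4ccccc4)c(OCc4ccccc4)c3)occc2=O)cc1 | intermediate
9 | 6-lithio derivative of 8 (lithium at the carbon next to the ring oxygen) | [Li]c1cc(=O)c(OCc2ccc(OC)cc2)c(-c2ccc(OCc3ccccc3)c(OCc3ccccc3)c2)o1 | intermediate
10 | lithium 1-{6-[3,4-bis(benzyloxy)phenyl]-5-[(4-methoxybenzyl)oxy]-4-oxo-4H-pyran-2-yl}-2-methoxy-4-oxocyclobut-2-en-1-olate (racemic) | [Li+].[O-]C1(c2cc(=O)c(OCc3ccc(OC)cc3)c(-c3ccc(OCc4ccccc4)c(OCc4ccccc4)c3)o2)C(OC)=CC1=O | intermediate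
11 | 1-{6-[3,4-bis(benzyloxy)phenyl]-5-[(4-methoxybenzyl)oxy]-4-oxo-4H-pyran-2-yl}-2-methoxy-4-oxocyclobut-2-en-1-yl acetate (racemic) | CC(=O)OC1(c2cc(=O)c(OCc3ccc(OC)cc3)c(-c3ccc(OCc4ccccc4)c(OCc4ccccc4)c3)o2)C(OC)=CC1=O | intermediate
12 | (Z)-dienylketene: 1-{6-[3,4-bis(benzyloxy)phenyl]-5-[(4-methoxybenzyl)oxy]-4-oxo-4H-pyran-2-yl}-2-methoxy-4-oxobuta-1,3-dien-1-yl acetate, ketenyl group cis to the pyranone | O=C=C/C(OC)=C(/OC(C)=O)c1cc(=O)c(OCc2ccc(OC)cc2)c(-c2ccc(OCc3ccccc3)c(OCc3ccccc3)c2)o1 | intermediate
13 | 8-acetoxy-2-[3,4-bis(benzyloxy)phenyl]-7-methoxy-3-[(4-methoxybenzyl)oxy]-4aH-chromene-4,5-dione (racemic at C4a) | COC1=CC(=O)C2C(=O)C(OCc3ccc(OC)cc3)=C(c3ccc(OCc4ccccc4)c(OCc4ccccc4)c3)OC2=C1OC(C)=O | intermediate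
14 | 8-acetoxy-2-[3,4-bis(benzyloxy)phenyl]-5-hydroxy-7-methoxy-3-[(4-methoxybenzyl)oxy]-4H-chromen-4-one | COc1cc(O)c2c(=O)c(OCc3ccc(OC)cc3)c(-c3ccc(OCc4ccccc4)c(OCc4ccccc4)c3)oc2c1OC(C)=O | intermediate
15 | gossypetin 7-methyl ether 8-acetate | COc1cc(O)c2c(=O)c(O)c(-c3ccc(O)c(O)c3)oc2c1OC(C)=O | target

**Step count and risk**
Total step count: 7. Longest linear sequence: 6 steps (4 → 15, steps 2 to 7); step 1 is a one-step side branch.

Steps most likely to fail:

1. Step 5. The deprotonation may be incomplete or unselective (loss of C5–H with ring opening, or attack of the lithiated pyranone on pyranone not yet metalated). Fallback, from 8 back to 11: zincation of 8 next to the ring oxygen with the mixed zinc amide TMP2Zn·2MgCl2·2LiCl (TMP = 2,2,6,6-tetramethylpiperidide, a base of the type that metalates chromones and 4-pyranones without ring cleavage) in THF at −30 °C would give the bis(pyranonyl)zinc F1. Iodolysis (I2) would give 2-[3,4-bis(benzyloxy)phenyl]-6-iodo-3-[(4-methoxybenzyl)oxy]-4H-pyran-4-one F2. Iodine–magnesium exchange with i-PrMgCl·LiCl at −78 °C would then give the chloromagnesium reagent F3, with the metalation site fixed by the halogen. Addition of F3 to 3 would give the chloromagnesium cyclobutenolate F4, and Ac2O in the same flask would give 11.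

2. Step 6. The ring opening may turn the acetoxy group inward, or the tertiary acetate may be lost before electrocyclization, so that the ketene decays instead of closing ring A. Fallback, from 10 back to 14: quenching 10 with aqueous NH4Cl in place of Ac2O would give the free 4-hydroxycyclobutenone F5, the classical substrate of this ring expansion. Heating F5 in degassed toluene at 110 °C under Ar would give the 5,8-dihydroxy-7-methoxyflavone F6 (a hydroquinone, kept from air). Ac2O (1.05 equiv) and pyridine in CH2Cl2 at 0 °C would then acetylate only the 8-OH, the 5-OH being held in its hydrogen bond to the C4 carbonyl, to give 14.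

3. Step 7. Cleavage of the 4-methoxybenzyl ether may be sluggish, with saturation of the C2=C3 bond or solvolysis of the acetate on prolonged exposure. Fallback, from 14 directly to 15: Lewis-acid dealkylation with BCl3 in the presence of pentamethylbenzene as cation scavenger in CH2Cl2 at −78 °C. The benzyl and 4-methoxybenzyl cations would be transferred to the scavenger, while the aryl acetate and the 7-methyl ether (not peri to the carbonyl) should persist. No new compound is made on the way.

**Further compounds**
F1 | step 5 | bis{6-[3,4-bis(benzyloxy)phenyl]-5-[(4-methoxybenzyl)oxy]-4-oxo-4H-pyran-2-yl}zinc | [Zn](c1cc(=O)c(OCc2ccc(OC)cc2)c(-c2ccc(OCc3ccccc3)c(OCc3ccccc3)c2)o1)c1cc(=O)c(OCc2ccc(OC)cc2)c(-c2ccc(OCc3ccccc3)c(OCc3ccccc3)c2)o1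
F2 | step 5 | 2-[3,4-bis(benzyloxy)phenyl]-6-iodo-3-[(4-methoxybenzyl)oxy]-4H-pyran-4-one | COc1ccc(COc2c(-c3ccc(OCc4ccccc4)c(OCc4ccccc4)c3)oc(I)cc2=O)cc1
F3 | step 5 | {6-[3,4-bis(benzyloxy)phenyl]-5-[(4-methoxybenzyl)oxy]-4-oxo-4H-pyran-2-yl}magnesium chloride | COc1ccc(COc2c(-c3ccc(OCc4ccccc4)c(OCc4ccccc4)c3)oc([Mg]Cl)cc2=O)cc1
F4 | step 5 | chloromagnesium 1-{6-[3,4-bis(benzyloxy)phenyl]-5-[(4-methoxybenzyl)oxy]-4-oxo-4H-pyran-2-yl}-2-methoxy-4-oxocyclobut-2-en-1-olate (racemic) | Cl[Mg]OC1(c2cc(=O)c(OCc3ccc(OC)cc3)c(-c3ccc(OCc4ccccc4)c(OCc4ccccc4)c3)o2)C(OC)=CC1=O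
F5 | step 6 | 4-{6-[3,4-bis(benzyloxy)phenyl]-5-[(4-methoxybenzyl)oxy]-4-oxo-4H-pyran-2-yl}-4-hydroxy-3-methoxycyclobut-2-en-1-one (racemic) | OC1(c2cc(=O)c(OCc3ccc(OC)cc3)c(-c3ccc(OCc4ccccc4)c(OCc4ccccc4)c3)o2)C(OC)=CC1=O
F6 | step 6 | 2-[3,4-bis(benzyloxy)phenyl]-5,8-dihydroxy-7-methoxy-3-[(4-methoxybenzyl)oxy]-4H-chromen-4-one | COc1cc(O)c2c(=O)c(OCc3ccc(OC)cc3)c(-c3ccc(OCc4ccccc4)c(OCc4ccccc4)c3)oc2c1O
F0 | step 7 | none | none
A1 | direct plan | quercetin | Oc1cc(O)c2c(=O)c(O)c(-c3ccc(O)c(O)c3)oc2c1
A2 | direct plan | quercetin pentaacetate | CC(=O)Oc1cc(OC(C)=O)c2c(=O)c(OC(C)=O)c(-c3ccc(OC(C)=O)c(OC(C)=O)c3)oc2c1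
A3 | direct plan | rhamnetin 3,3',4',5-tetraacetate | COc1cc(OC(C)=O)c2c(=O)c(OC(C)=O)c(-c3ccc(OC(C)=O)c(OC(C)=O)c3)oc2c1
A4 | direct plan | 3,3',4'-tri-O-benzylrhamnetin | COc1cc(O)c2c(=O)c(OCc3ccccc3)c(-c3ccc(OCc4ccccc4)c(OCc4ccccc4)c3)oc2c1
A5 | direct plan | 8-acetoxy-3,3',4'-tri-O-benzylrhamnetin | COc1cc(O)c2c(=O)c(OCc3ccccc3)c(-c3ccc(OCc4ccccc4)c(OCc4ccccc4)c3)oc2c1OC(C)=O
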